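**Retrosynthetic overview**

1. The senecioate is put on last (shikonin + 3-methylbut-2-enoic acid); before that the naphthazarin is carried as a 5,8-bis(MOM) ether whose C1–C4 ring is at the hydroquinone level (mono-silyl ether) and is then oxidised to the quinone.
2. Key disconnection: the C1–C4 ring (C1, C2, C3, C4, C4a, C8a) is opened at C1–C2 and at C4–C4a. This gives an aryl aldehyde (C1 already on C8a, a temporary Me3Si on C4a) and a (Z)-β-iodo enamide that brings C2, C3, C4 and the finished C1' stereocentre.
3. Enabling feature: the oxygen on C1 is 1,4 to C4a (O–C1–C8a–C4a), and C4a is flanked by the C5 oxygen of the benzenoid ring. Once C2 has added to C1, the new alkoxide can take silicon from C4a ([1,4]-Brook); the C4a anion, held next to C4 by the Z C2=C3 bond, then closes the ring on the amide.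
4. The C1' centre comes from asymmetric transfer hydrogenation of an alkynyl ketone; the same alkyne later becomes C2=C3 by anti hydroiodination of the derived ynamide.
5. Ring order: the benzenoid ring (C4a–C8a) is bought as 2,5-dihydroxybenzaldehyde; the C1–C4 ring is formed in the key step, aromatised by tautomerisation and oxidised. The C4a–Si bond and the MOM and TBS groups are not in the target and are removed.

Key step: step 9

Remark: atom numbers (C1–C4, C4a, C5–C8, C8a, side-chain C1') are those of the target naphthalene-1,4-dione with C2 bearing the side chain; compound 22 is written as its aromatic naphthol tautomer.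

**Step 1**
Reactants: 1 4-methylpent-3-enoic acid
Product: 2 N-methoxy-N,4-dimethylpent-3-enamide
Conditions: CDI, CH2Cl2, 0 °C to rt; then MeNH(OMe)·HCl, rt
Reagents that add atoms: N,O-dimethylhydroxylamine hydrochloride, CNOC.Cl
Why: Weinreb amide formation through the acyl imidazole is mild enough to leave the β,γ-alkene where it is.

**Step 2**
Reactants: 2 N-methoxy-N,4-dimethylpent-3-enamide; 3 ethynyltrimethylsilane
Product: 5 6-methyl-1-(trimethylsilyl)hept-5-en-1-yn-3-one, via lithium (trimethylsilyl)acetylide 4 (not isolated)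
Conditions: 3, n-BuLi, THF, −78 °C; then 2, −78 to −20 °C; sat. aq. NH4Cl
Reagents that add atoms: none
Why: Weinreb ketone synthesis, in which the chelated tetrahedral adduct stops at the ynone and the low temperature limits enolisation of the doubly activated CH2.

**Step 3**
Reactants: 5 6-methyl-1-(trimethylsilyl)hept-5-en-1-yn-3-one
Product: 6 (3R)-6-methyl-1-(trimethylsilyl)hept-5-en-1-yn-3-ol
Conditions: Ru[(R,R)-TsNCH(Ph)CH(Ph)NH](p-cymene) (cat.), i-PrOH, rt
Reagents that add atoms: none
Why: Noyori asymmetric transfer hydrogenation of an alkynyl ketone under base-free conditions, where the alkynyl group takes the place of the aryl group in the usual transition state, so the (R,R)-catalyst should give the R carbinol (to be confirmed by Mosher ester analysis) without touching either C–C multiple bond.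

**Step 4**
Reactants: 6 (3R)-6-methyl-1-(trimethylsilyl)hept-5-en-1-yn-3-ol
Product: 7 tert-butyldimethyl{[(3R)-6-methyl-1-(trimethylsilyl)hept-5-en-1-yn-3-yl]oxy}silane
Conditions: TBSCl, imidazole, DMF, rt
Reagents that add atoms: tert-butyldimethylsilyl chloride, CC(C)(C)[Si](C)(C)Cl
Why: standard O-silylation of the secondary propargylic alcohol, which does not touch the stereocentre.

**Step 5**
Reactants: 7 tert-butyldimethyl{[(3R)-6-methyl-1-(trimethylsilyl)hept-5-en-1-yn-3-yl]oxy}silane; 8 morpholine-4-carbonyl chloride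
Product: 10 (4R)-4-(tert-butyldimethylsilyloxy)-7-methyl-1-(morpholin-4-yl)oct-6-en-2-yn-1-one, via lithium acetylide 9 (not isolated)
Conditions: MeLi·LiBr, THF, 0 °C to rt; then 8, −78 °C to rt
Reagents that add atoms: none
Why: methyllithium cleaves the alkynyl C–SiMe3 bond selectively (the TBS ether is inert) and the lithium acetylide is C-acylated by the carbamoyl chloride, a known route to alk-2-ynamides.

**Step 6**
Reactants: 10 (4R)-4-(tert-butyldimethylsilyloxy)-7-methyl-1-(morpholin-4-yl)oct-6-en-2-yn-1-one
Product: 11 (2Z,4R)-4-(tert-butyldimethylsilyloxy)-3-iodo-7-methyl-1-(morpholin-4-yl)octa-2,6-dien-1-one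
Conditions: LiI, AcOH, MeCN, 70 °C
Reagents that add atoms: lithium iodide, [Li+].[I-]
Why: conjugate hydroiodination of an alk-2-ynamide, in which iodide adds to the β-carbon and protonation occurs anti, should place iodine cis to the amide carbonyl (Z) while the C4 stereocentre is a spectator.

**Step 7**
Reactants: 12 2,5-dihydroxybenzaldehyde
Product: 13 2,5-bis(methoxymethoxy)benzaldehyde
Conditions: MOMCl, i-Pr2NEt, CH2Cl2, 0 °C to reflux
Reagents that add atoms: chloromethyl methyl ether, COCCl
Why: O-alkylation of both phenols gives acetal ethers that later serve as ortho-directing groups and come off with mild acid.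

**Step 8**
Reactants: 13 2,5-bis(methoxymethoxy)benzaldehyde
Product: 16 3,6-bis(methoxymethoxy)-2-(trimethylsilyl)benzaldehyde, via lithium amino alkoxide 14 (not isolated), via ortho-lithiated amino alkoxide 15 (not isolated)
Conditions: LiN(Me)CH2CH2NMe2, THF, −20 °C; n-BuLi, −20 °C; Me3SiCl, −78 °C to rt; cold aq. citric acid
Reagents that add atoms: chlorotrimethylsilane, C[Si](C)(C)Cl
Why: directed ortho-metalation of an in situ α-amino alkoxide, where the only free position next to the masked aldehyde is also ortho to a MOM ether, so both directing groups should put lithium and then silicon on that carbon before aqueous acid returns the aldehyde.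

**Step 9**
Reactants: 11 (2Z,4R)-4-(tert-butyldimethylsilyloxy)-3-iodo-7-methyl-1-(morpholin-4-yl)octa-2,6-dien-1-one; 16 3,6-bis(methoxymethoxy)-2-(trimethylsilyl)benzaldehyde
Product: 22 3-[(1R)-1-(tert-butyldimethylsilyloxy)-4-methylpent-3-en-1-yl]-5,8-bis(methoxymethoxy)-4-(trimethylsilyloxy)naphthalen-1-ol, via vinyllithium 17 (not isolated), via lithium alkoxide adduct 18 (not isolated), via Brook aryllithium 19 (not isolated), via cyclic amino alkoxide 20 (not isolated), via silyloxy dienone 21 (not isolated)
Conditions: 11, t-BuLi (2 equiv), Et2O, −100 °C; then 16 in THF, −100 to −78 °C; then HMPA, −78 to −20 °C; sat. aq. NH4Cl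
Reagents that add atoms: none
Why: Proposed new method: iodine–lithium exchange on 11 gives the chelated (Z)-β-lithio enamide 17, which adds to the aldehyde carbon C1 of 16 (C1–C2 bond); the lithium alkoxide 18 is 1,4 to the aryl silicon, so HMPA should trigger a [1,4]-Brook shift of Me3Si from C4a to oxygen, giving aryllithium 19 (stabilised by the ortho OMOM), which attacks the cis-disposed amide carbon C4 (C4–C4a bond) to give 20; on quench 20 loses morpholine to dienone 21, which tautomerises to the aromatic silyl ether 22. The closest known reaction types are type 2 anion relay chemistry of ortho-silyl benzaldehydes (addition, sp2 C-to-O [1,4]-Brook rearrangement, electrophile capture) and the Parham cyclisation of aryllithiums onto tertiary amides; what is new is that the first nucleophile carries the electrophile, so the relay becomes a [3+3] annulation. The six-membered carbocycle closes by 6-exo-trig addition of the aryllithium to the amide carbonyl. The carbinol centre formed at C1 arises without control and is erased on aromatisation, while C1' is never deprotonated or ionised and should keep its R configuration. The step needs chemoselectivity (no aryl anion before the C1–C2 bond exists, no lactonisation) and a cis relationship between C1 and C4: the silicon switch, the tertiary amide (inert to the alkoxide and to intermolecular attack at −100 °C) and the Z iodide with retentive exchange are meant to secure these.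

**Step 10**
Reactants: 22 3-[(1R)-1-(tert-butyldimethylsilyloxy)-4-methylpent-3-en-1-yl]-5,8-bis(methoxymethoxy)-4-(trimethylsilyloxy)naphthalen-1-ol (used crude)
Product: 23 2-[(1R)-1-(tert-butyldimethylsilyloxy)-4-methylpent-3-en-1-yl]-5,8-bis(methoxymethoxy)naphthalene-1,4-dione
Conditions: PhI(OAc)2, MeCN, 0 °C
Reagents that add atoms: none
Why: two-electron oxidation of a para-silyloxy naphthol by a hypervalent iodine reagent, with transfer of the silyl group to acetate, should give the 1,4-quinone while the MOM-protected ring, which is much harder to oxidise, stays intact.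

**Step 11**
Reactants: 23 2-[(1R)-1-(tert-butyldimethylsilyloxy)-4-methylpent-3-en-1-yl]-5,8-bis(methoxymethoxy)naphthalene-1,4-dione
Product: 24 2-[(1R)-1-(tert-butyldimethylsilyloxy)-4-methylpent-3-en-1-yl]-5,8-dihydroxynaphthalene-1,4-dione
Conditions: TFA, CH2Cl2, H2O, 0 °C
Reagents that add atoms: none
Why: acid hydrolysis of the two aryl MOM acetals is helped by hydrogen bonding of the freed peri hydroxyls to the quinone carbonyls, and the side-chain oxygen is still a silyl ether, so it can neither ionise nor add to the alkene.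

**Step 12**
Reactants: 24 2-[(1R)-1-(tert-butyldimethylsilyloxy)-4-methylpent-3-en-1-yl]-5,8-dihydroxynaphthalene-1,4-dione
Product: 25 5,8-dihydroxy-2-[(1R)-1-hydroxy-4-methylpent-3-en-1-yl]naphthalene-1,4-dione (shikonin)
Conditions: HF·pyridine, pyridine, THF, 0 °C to rt
Reagents that add atoms: none
Why: fluoride-driven cleavage of the secondary TBS ether under buffered conditions breaks only the O–Si bond, so the carbinol configuration is retained.

**Step 13**
Reactants: 25 shikonin; 26 3-methylbut-2-enoic acid
Product: 27 (1R)-1-(5,8-dihydroxy-1,4-dioxo-1,4-dihydronaphthalen-2-yl)-4-methylpent-3-en-1-yl 3-methylbut-2-enoate (target)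
Conditions: DCC, DMAP (cat.), CH2Cl2, 0 °C to rt
Reagents that add atoms: none
Why: Steglich esterification should acylate the side-chain alcohol with retention (the C–O bond is not broken), because both phenols are tied up in hydrogen bonds to the quinone carbonyls, and carbodiimide activation avoids the ketene pathway that would move the senecioyl double bond out of conjugation.

**Compound list**

1 | 4-methylpent-3-enoic acid | CC(C)=CCC(=O)O | starting material
2 | N-methoxy-N,4-dimethylpent-3-enamide | CC(C)=CCC(=O)N(C)OC | intermediate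
3 | ethynyltrimethylsilane | C#C[Si](C)(C)C | starting material
4 | [(trimethylsilyl)ethynyl]lithium | [Li]C#C[Si](C)(C)C | intermediate
5 | 6-methyl-1-(trimethylsilyl)hept-5-en-1-yn-3-one | CC(C)=CCC(=O)C#C[Si](C)(C)C | intermediate
6 | (3R)-6-methyl-1-(trimethylsilyl)hept-5-en-1-yn-3-ol | CC(C)=CC[C@@H](O)C#C[Si](C)(C)C | intermediate
7 | tert-butyldimethyl{[(3R)-6-methyl-1-(trimethylsilyl)hept-5-en-1-yn-3-yl]oxy}silane | CC(C)=CC[C@@H](O[Si](C)(C)C(C)(C)C)C#C[Si](C)(C)C | intermediate
8 | morpholine-4-carbonyl chloride | O=C(Cl)N1CCOCC1 | starting material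
9 | [(3R)-3-(tert-butyldimethylsilyloxy)-6-methylhept-5-en-1-yn-1-yl]lithium | CC(C)=CC[C@@H](O[Si](C)(C)C(C)(C)C)C#C[Li] | intermediate
10 | (4R)-4-(tert-butyldimethylsilyloxy)-7-methyl-1-(morpholin-4-yl)oct-6-en-2-yn-1-one | CC(C)=CC[C@@H](O[Si](C)(C)C(C)(C)C)C#CC(=O)N1CCOCC1 | intermediate
11 | (2Z,4R)-4-(tert-butyldimethylsilyloxy)-3-iodo-7-methyl-1-(morpholin-4-yl)octa-2,6-dien-1-one | CC(C)=CC[C@@H](O[Si](C)(C)C(C)(C)C)/C(I)=C/C(=O)N1CCOCC1 | intermediate
12 | 2,5-dihydroxybenzaldehyde | O=Cc1cc(O)ccc1O | starting material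
13 | 2,5-bis(methoxymethoxy)benzaldehyde | O=Cc1cc(OCOC)ccc1OCOC | intermediate
14 | lithium [2,5-bis(methoxymethoxy)phenyl]{[2-(dimethylamino)ethyl](methyl)amino}methanolate | [Li+].[O-]C(N(C)CCN(C)C)c1cc(OCOC)ccc1OCOC | intermediate
15 | ring-lithiated derivative of 14, lithium on the carbon between the aminal carbon and the 5-OMOM group | [Li+].[O-]C(N(C)CCN(C)C)c1c([Li])c(OCOC)ccc1OCOC | intermediate
16 | 3,6-bis(methoxymethoxy)-2-(trimethylsilyl)benzaldehyde | O=Cc1c([Si](C)(C)C)c(OCOC)ccc1OCOC | intermediate
17 | (4R)-4-(tert-butyldimethylsilyloxy)-3-lithio-7-methyl-1-(morpholin-4-yl)octa-2,6-dien-1-one, lithium cis to the amide carbonyl | CC(C)=CC[C@@H](O[Si](C)(C)C(C)(C)C)/C([Li])=C/C(=O)N1CCOCC1 | intermediate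
18 | lithium alkoxide from addition of 17 to 16: (4R)-3-{[3,6-bis(methoxymethoxy)-2-(trimethylsilyl)phenyl](oxido)methyl}-4-(tert-butyldimethylsilyloxy)-7-methyl-1-(morpholin-4-yl)octa-2,6-dien-1-one lithium salt, carbinol carbon cis to the amide carbonyl, both carbinol epimers | [Li+].CC(C)=CC[C@@H](O[Si](C)(C)C(C)(C)C)/C(=C/C(=O)N1CCOCC1)C([O-])c1c([Si](C)(C)C)c(OCOC)ccc1OCOC | intermediate
19 | aryllithium after the silyl shift: (4R)-4-(tert-butyldimethylsilyloxy)-3-{[2-lithio-3,6-bis(methoxymethoxy)phenyl](trimethylsilyloxy)methyl}-7-methyl-1-(morpholin-4-yl)octa-2,6-dien-1-one, same alkene geometry | CC(C)=CC[C@@H](O[Si](C)(C)C(C)(C)C)/C(=C/C(=O)N1CCOCC1)C(O[Si](C)(C)C)c1c([Li])c(OCOC)ccc1OCOC | intermediate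
20 | lithium 3-[(1R)-1-(tert-butyldimethylsilyloxy)-4-methylpent-3-en-1-yl]-5,8-bis(methoxymethoxy)-1-(morpholin-4-yl)-4-(trimethylsilyloxy)-1,4-dihydronaphthalen-1-olate | [Li+].CC(C)=CC[C@@H](O[Si](C)(C)C(C)(C)C)C1=CC([O-])(N2CCOCC2)c2c(OCOC)ccc(OCOC)c2C1O[Si](C)(C)C | intermediate
21 | 3-[(1R)-1-(tert-butyldimethylsilyloxy)-4-methylpent-3-en-1-yl]-5,8-bis(methoxymethoxy)-4-(trimethylsilyloxy)naphthalen-1(4H)-one, both C4 epimers | CC(C)=CC[C@@H](O[Si](C)(C)C(C)(C)C)C1=CC(=O)c2c(OCOC)ccc(OCOC)c2C1O[Si](C)(C)C | intermediate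
22 | 3-[(1R)-1-(tert-butyldimethylsilyloxy)-4-methylpent-3-en-1-yl]-5,8-bis(methoxymethoxy)-4-(trimethylsilyloxy)naphthalen-1-ol | CC(C)=CC[C@@H](O[Si](C)(C)C(C)(C)C)c1cc(O)c2c(OCOC)ccc(OCOC)c2c1O[Si](C)(C)C | intermediate
23 | 2-[(1R)-1-(tert-butyldimethylsilyloxy)-4-methylpent-3-en-1-yl]-5,8-bis(methoxymethoxy)naphthalene-1,4-dione | CC(C)=CC[C@@H](O[Si](C)(C)C(C)(C)C)C1=CC(=O)c2c(OCOC)ccc(OCOC)c2C1=O | intermediate
24 | 2-[(1R)-1-(tert-butyldimethylsilyloxy)-4-methylpent-3-en-1-yl]-5,8-dihydroxynaphthalene-1,4-dione | CC(C)=CC[C@@H](O[Si](C)(C)C(C)(C)C)C1=CC(=O)c2c(O)ccc(O)c2C1=O | intermediate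
25 | 5,8-dihydroxy-2-[(1R)-1-hydroxy-4-methylpent-3-en-1-yl]naphthalene-1,4-dione (shikonin) | CC(C)=CC[C@@H](O)C1=CC(=O)c2c(O)ccc(O)c2C1=O | intermediate
26 | 3-methylbut-2-enoic acid | CC(C)=CC(=O)O | starting material
27 | (1R)-1-(5,8-dihydroxy-1,4-dioxo-1,4-dihydronaphthalen-2-yl)-4-methylpent-3-en-1-yl 3-methylbut-2-enoate | CC(C)=CC[C@@H](OC(=O)C=C(C)C)C1=CC(=O)c2c(O)ccc(O)c2C1=O | target

**Totals**

Total step count: 13. Longest linear sequence: 11 steps (steps 1–6, then 9–13); steps 7–8 make the aryl aldehyde that joins at step 9.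

**Steps most likely to fail**

1. Step 9 (Proposed new method). The hindered vinyllithium may add too slowly to the doubly ortho-substituted aldehyde and instead lose silanolate (allene formation) or be protonated. The silyl shift may also stall at the alkoxide, or the aryl anion may be protonated before it reaches the amide. The fallback sets out from 13 and 11 and comes back at 22, using only known steps. Compound 13 would be ortho-lithiated as in step 8 but quenched with BrCF2CF2Br to give 2-bromo-3,6-bis(methoxymethoxy)benzaldehyde F1. Iodine–magnesium exchange on 11 (i-PrMgCl·LiCl, THF, −40 °C) and addition to F1 would give (4R)-3-{[2-bromo-3,6-bis(methoxymethoxy)phenyl](hydroxy)methyl}-4-(tert-butyldimethylsilyloxy)-7-methyl-1-(morpholin-4-yl)octa-2,6-dien-1-one F2, with the carbinol carbon cis to the amide carbonyl. Silylation (Me3SiCl, imidazole, CH2Cl2) would give its trimethylsilyl ether, (4R)-3-{[2-bromo-3,6-bis(methoxymethoxy)phenyl](trimethylsilyloxy)methyl}-4-(tert-butyldimethylsilyloxy)-7-methyl-1-(morpholin-4-yl)octa-2,6-dien-1-one F3. Bromine–lithium exchange (t-BuLi, THF, −100 °C) followed by Parham cyclisation onto the morpholine amide, quench and the same tautomerisation should then deliver 22.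

2. Step 6. Acid may strip the silyl ether, after which any E hydroxy amide can lactonise with loss of morpholine; HI may add to the trisubstituted alkene; and long heating may erode the Z geometry. The fallback sets out from 10 and comes back at 11. Desilylation (Bu4NF, THF) would give (4R)-4-hydroxy-7-methyl-1-(morpholin-4-yl)oct-6-en-2-yn-1-one F4. Hydroxyl-directed ruthenium-catalysed trans-hydrostannation ([Cp*RuCl]4 cat., Bu3SnH, CH2Cl2) should place tin on the carbon next to the carbinol and cis to the carbonyl, giving (2Z,4R)-4-hydroxy-7-methyl-1-(morpholin-4-yl)-3-(tributylstannyl)octa-2,6-dien-1-one F5. Iododestannylation with retention (I2, CH2Cl2, 0 °C) would give (2Z,4R)-4-hydroxy-3-iodo-7-methyl-1-(morpholin-4-yl)octa-2,6-dien-1-one F6, and immediate resilylation (TBSCl, imidazole) would return 11.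

3. Step 3. The skipped alkene of 5 may migrate into conjugation with the ynone before hydride transfer, and facial selectivity may be incomplete. The fallback sets out from 3 and comes back at 6, building the carbinol without any enolisable ketone. Formylation of the lithium acetylide of 3 (n-BuLi, then DMF) would give 3-(trimethylsilyl)prop-2-ynal F7. Brown allylboration with (+)-Ipc2B(allyl) (Et2O, −78 °C; then NaOH, H2O2), the reagent enantiomer being chosen to give the R carbinol, would give (3R)-1-(trimethylsilyl)hex-5-en-1-yn-3-ol F8. Cross-metathesis with 2-methylbut-2-ene (second-generation Grubbs catalyst RuCl2(=CHPh)(PCy3)(H2IMes), CH2Cl2, 40 °C) would turn the allyl group into the prenyl group and give 6.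

**Further compounds**

F1 | step 9 | 2-bromo-3,6-bis(methoxymethoxy)benzaldehyde | O=Cc1c(Br)c(OCOC)ccc1OCOC
F2 | step 9 | (4R)-3-{[2-bromo-3,6-bis(methoxymethoxy)phenyl](hydroxy)methyl}-4-(tert-butyldimethylsilyloxy)-7-methyl-1-(morpholin-4-yl)octa-2,6-dien-1-one, carbinol carbon cis to the amide carbonyl, both carbinol epimers | CC(C)=CC[C@@H](O[Si](C)(C)C(C)(C)C)/C(=C/C(=O)N1CCOCC1)C(O)c1c(Br)c(OCOC)ccc1OCOC
F3 | step 9 | (4R)-3-{[2-bromo-3,6-bis(methoxymethoxy)phenyl](trimethylsilyloxy)methyl}-4-(tert-butyldimethylsilyloxy)-7-methyl-1-(morpholin-4-yl)octa-2,6-dien-1-one, same geometry | CC(C)=CC[C@@H](O[Si](C)(C)C(C)(C)C)/C(=C/C(=O)N1CCOCC1)C(O[Si](C)(C)C)c1c(Br)c(OCOC)ccc1OCOC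
F4 | step 6 | (4R)-4-hydroxy-7-methyl-1-(morpholin-4-yl)oct-6-en-2-yn-1-one | CC(C)=CC[C@@H](O)C#CC(=O)N1CCOCC1
F5 | step 6 | (2Z,4R)-4-hydroxy-7-methyl-1-(morpholin-4-yl)-3-(tributylstannyl)octa-2,6-dien-1-one | CC(C)=CC[C@@H](O)/C(=C/C(=O)N1CCOCC1)[Sn](CCCC)(CCCC)CCCC
F6 | step 6 | (2Z,4R)-4-hydroxy-3-iodo-7-methyl-1-(morpholin-4-yl)octa-2,6-dien-1-one | CC(C)=CC[C@@H](O)/C(I)=C/C(=O)N1CCOCC1
F7 | step 3 | 3-(trimethylsilyl)prop-2-ynal | C[Si](C)(C)C#CC=O
F8 | step 3 | (3R)-1-(trimethylsilyl)hex-5-en-1-yn-3-ol | C=CC[C@@H](O)C#C[Si](C)(C)C
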